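Remark on numbering and on the reading of the target: daucane numbering is used for all ring compounds (C1 = quaternary ring-fusion carbon with methyl C15; C2, C3, C4 = the other cyclopentane carbons, isopropyl on C4; C5 = ring-fusion CH; C6 to C10 = the other cycloheptane carbons, methyl C14 on C8). β is the face of the C1 methyl. The SMILES is read as (1S,2S,4S,5R,6S,8R,9S), that is 2β-OAc, 4β-OH, 6β-veratroyloxy, 8β,9β-epoxide, 5α-H.

## Structural features

The target is a daucane sesquiterpenoid diester: a bicyclo[5.3.0]decane in which the cyclopentane C1–C5 and the cycloheptane C1, C5–C10 share the C1–C5 bond, with a methyl on quaternary C1, an isopropyl on C4 and a methyl on C8. It has seven stereocentres; C1/C2 and C4/C5/C6 are contiguous, the ring fusion is trans (C1 methyl β, H5 α), and every oxygen (2-OAc, 4-OH, 6-OCOAr, 8,9-epoxide) lies on the β face, syn to the C1 methyl. C4 is a tertiary carbinol β to both the C2 and the C6 oxygen, so it is at risk of elimination or retro-aldol cleavage whenever C2 or C6 is a carbonyl group. The trisubstituted epoxide is acid-sensitive and the two different esters are sensitive to base and hydride, which pushes epoxide and acyl groups to the end. The real difficulty is the quaternary C1 at the trans fusion of a five- and a seven-membered ring, together with the axial 6β and the tertiary 4β oxygen, both syn to the C1 methyl. The feature that the key step exploits: the ring carbons C5–C6–C7–C8–C9–C10, with oxygen on C6, methyl on C8 and the side chain on C5, are a 2-methoxy-4-methylphenyl ring into which one carbon, C1, is inserted between C5 and C10. C1 is also the atom that closes the cyclopentane through C2–C3–C4, so a carbene at C1 can make both rings and the quaternary centre in one event.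

## Logic of the disconnections

25 ⇒ 23 + 24. The C6–O acyl bond is cut first, because the aryl ester tolerates neither hydride nor strong base and 24 is bought. No stereocentre is lost. The forward step must acylate an axial, hindered secondary hydroxyl next to a tertiary hydroxyl, an acetate and an epoxide, so it has to be a basic, nucleophile-catalysed acylation.

23 ⇒ 22. The C8–O and C9–O bonds are cut. The epoxide is the most acid-sensitive group, and the free 6β-hydroxyl of 22 is homoallylic to C8=C9 and can deliver oxygen to the β face. Two stereocentres disappear. The forward step must override the steric preference for the α face.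

22 ⇒ 21 ⇒ 20. The O–Si bond at C6 and the O–acyl bond at C2 are cut. They encode the differentiation of the two secondary hydroxyls, which is made in time: O6 is silylated (in 16) before O2 exists as a hydroxyl. The tertiary C4 hydroxyl must stay free and desilylation must spare the acetate.

20 ⇒ 19 ⇒ 18 ⇒ 17. The C4–O and C3–H bonds, then the epoxide and the C2–H bond are cut, so that the tertiary carbinol is traced back to the C3=C4 bond of a cyclopentenone. C2 and C4 are removed as stereocentres and left to be relayed from C1: hydride adds to C2 anti to the C1 methyl, the 2β-hydroxyl steers the epoxide to the β face, and hydride opens it at secondary C3. At this stage C6 must not be a carbonyl (C5 would become labile) and C8=C9 must not be epoxidised; the silyl ether on O6 ensures both.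

17 ⇒ 16 ⇒ 15. The C3=C4 bond is cut back to C3–H and C4–H through a silyl enol ether. C2 can enolise only towards C3 because C1 is quaternary, and the same silylating agent caps O6. The dehydrogenation must leave C8=C9 alone.

15 ⇒ 14 ⇒ 13 ⇒ 12 ⇒ 11 ⇒ 10. The C6–H bond (hydride) and the C7–H and C10–H bonds (two electrons and two protons added to the ends of the C7=C8–C9=C10 diene of a dienone) are cut, with C2 masked as a ketal in between. The seven-membered ring returns to the oxidation level of a ring-expanded arene, and the C8=C9 bond of the target is what is left of the diene. Hydride must reach C6 anti to the C1 methyl, 12 must be protonated kinetically at C7, and only the saturated C2 ketone may be ketalised.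

10 ⇒ 9 ⇒ 8 ⇒ 7 (key). The bonds C1–C5 and C1–C10 are cut and C5–C10 is restored, the C6 ketone reverting to a methoxy group: the seven-membered ring becomes a benzene ring and C1 a diazo carbon. In one sentence, the route is an intramolecular Buchner ring expansion of 7. The cut opens both rings at once, removes the quaternary C1 and the ring-fusion centre C5, and leaves an acyclic compound with one stereocentre (C4). The forward step must add the carbenoid to the arene faster than to C–H bonds, at the unsubstituted ortho bond, with facial control from C4, and C5 must settle trans on hydrolysis.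

7 ⇒ 6 ⇒ 5. The C1=N2 bond is cut (diazo transfer through 6). Enolisation of 5 must go towards C1 and not towards C3.

5 ⇒ 3 + 4. The C4–C5 (alkyl–aryl) bond is cut. A catalytic asymmetric conjugate addition sets C4, the only stereocentre made by a chiral catalyst, and brings in all six arene carbons of the future seven-membered ring with 4. It must be enantioselective with an ortho-substituted arylboron reagent and a β-branched enone.

3 ⇒ 1 + 2. The C3=C4 bond is cut by a phosphonate olefination; both partners are bought.

## Other disconnections considered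

Alternative 1: (the first that comes to mind) cut C8=C9 by ring-closing metathesis. Forward key step: second-generation Grubbs catalyst on the 8,9-seco diene A1 would give 20. A1 would come from a 2-methylcyclopentenone by conjugate addition, enolate allylation, a carbonyl addition at C6 and an isopropyl-metal addition at C4. The metathesis closes one ring and creates no stereocentre. All five cyclopentane-borne stereocentres (C1, C2, C4, C5, C6) must already be in A1, each from its own substrate-controlled event, among them the C6 carbinol (acyclic induction of uncertain sense) and the C4 carbinol (addition to a ketone with two β-oxygen substituents). The chosen step makes C1 with both rings from a three-step precursor and lets C1 set the rest.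

Alternative 2: cut C1–C5 and reconnect C1–C6, which gives a decalin. Forward key step: base-induced pinacol-type 1,2-shift in the cis-decalin hydroxy mesylate A2; C1 migrates from C6 to C5 with inversion at C5, and the two six-membered rings become the five- and seven-membered rings of enedione A3. The shift is stereospecific and would give the trans fusion directly. However, A2 needs the C5 and C6 oxygens cis to the angular methyl, the face that dihydroxylation or epoxidation of an octalin should avoid. A Diels–Alder entry from a 2,5-dialkylquinone has no handle for regiocontrol (position of the C8 methyl) or for absolute configuration. A3 is a vinylogous β-diketone whose C5 can epimerise, so the gain of the stereospecific shift may be lost. A2 would need more steps than the whole sequence to 10.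

Alternative 3: cut C1–C5 and C9–C10 and reconnect C5–C9 (two-carbon ring expansion). Forward key step: intramolecular de Mayo reaction of dione A4: [2+2] photocycloaddition of the enol double bond C5=C9 to the isopropenyl group C1=C10, then retro-aldol cleavage of C5–C9, would give diketone A5 with both rings and the quaternary C1. As a cascade it is as powerful as the chosen step. However, A4 carries the C4 oxygen β to both carbonyl groups of an enolisable dione and should lose it by β-elimination. Its assembly (a tertiary carbinol carbon on C5 of a 1,3-dione) has no simple solution. The C9 carbonyl of A5 must be turned into the C8=C9 olefin with regiocontrol, and C5 is again set only by protonation. The arene route takes the C6 oxygen, the C8 methyl and the position of C8=C9 from a bought benzene ring.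

Key step: step 4

## Route

Step 1
Reactants: 1 2-methylpropanal; 2 diethyl (2-oxobutyl)phosphonate
Product: 3 (E)-6-methylhept-4-en-3-one
Conditions: NaH, THF, 0 °C to rt
Reagents that add atoms: none
Why: Horner–Wadsworth–Emmons olefination; the stabilised β-keto phosphonate anion should give the (E)-enone.

Step 2
Reactants: 3 (E)-6-methylhept-4-en-3-one; 4 (2-methoxy-4-methylphenyl)boronic acid
Product: 5 (R)-5-(2-methoxy-4-methylphenyl)-6-methylheptan-3-one
Conditions: Rh(acac)(C2H4)2 (3 mol%), (R)-BINAP (3.3 mol%), dioxane/H2O 10:1, 100 °C
Reagents that add atoms: none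
Why: Hayashi–Miyaura reaction (rhodium-catalysed asymmetric 1,4-addition): the aryl–rhodium species with (R)-BINAP adds to one face of the s-cis (E)-enone and sets C4 as (R), the only stereocentre made by a chiral catalyst; if the sense of induction is the opposite, (S)-BINAP is used.

Step 3
Reactants: 5 (R)-5-(2-methoxy-4-methylphenyl)-6-methylheptan-3-one
Product: 7 (R)-2-diazo-5-(2-methoxy-4-methylphenyl)-6-methylheptan-3-one, via trifluoroacetyl diketone 6 (not isolated)
Conditions: LiHMDS, THF, −78 °C; CF3CO2CH2CF3; then MsN3, Et3N, H2O, MeCN, rt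
Reagents that add atoms: methanesulfonyl azide, CS(=O)(=O)N=[N+]=[N-] (the two diazo nitrogens); 2,2,2-trifluoroethyl trifluoroacetate, O=C(OCC(F)(F)F)C(F)(F)F (its trifluoroacetyl group is in 6 only and is lost again)
Why: Detrifluoroacetylative diazo transfer (Regitz type): LiHMDS should deprotonate kinetically at the less hindered C1 methylene (C3 is flanked by the branched C4), the enolate is trifluoroacetylated to 6, and 6 takes the diazo group from the sulfonyl azide with loss of the trifluoroacetyl group; C4 is untouched.

Step 4
Reactants: 7 (R)-2-diazo-5-(2-methoxy-4-methylphenyl)-6-methylheptan-3-one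
Product: 10 (4βH,5αH)-dauca-7,9-diene-2,6-dione, via norcaradiene 8 (not isolated), via trienol methyl ether 9 (not isolated)
Conditions: Rh2(OAc)4 (1 mol%), CH2Cl2, 40 °C, slow addition of 7; then 1 M HCl, THF, rt
Reagents that add atoms: water, O
Why: Rh2(OAc)4 turns the diazo group of 7 into an electrophilic rhodium carbenoid at C1, which adds across the ipso–ortho bond C5–C10 of the arene (intramolecular cyclopropanation; the C1–C5 bond closes the five-membered ring over the three-atom tether C2–C3–C4) to give 8. Thermal disrotatory 6π electrocyclic opening of the C5–C10 bond then turns the six-membered ring of 8 into the seven-membered ring of 9, with C1 inserted between C5 and C10; this is the intramolecular Buchner reaction, known for 2-diazo-5-arylpentan-3-ones (angular methyl) and for diazo ketones with a benzylic alkyl substituent. The quaternary centre C1 is controlled by C4: allylic 1,3-strain keeps the C4–H in the arene plane next to the methoxy group, the isopropyl group then occupies the arene face opposite to the tether, and the carbenoid is delivered so that the C1 methyl ends trans to the isopropyl group. The methoxy-bearing ortho carbon is not attacked (addition to a substituted ortho bond is disfavoured), which fixes C6 as the oxygen-bearing and C8 as the methyl-bearing ring carbon; the quaternary C1 blocks 1,5-hydrogen shifts in 9. The step needs chemoselectivity for the electron-rich arene over insertion into the isopropyl C–H bond and over 1,2-hydride shift from the C1 methyl, which slow addition to a rhodium carboxylate should secure. Dilute acid then protonates the enol ether of 9 at C5 and hydrolyses it to the C6 ketone under conditions too mild for rearrangement to a tetralone; C5 equilibrates through the dienol and should settle trans-fused, because only then is the C5–C6 bond anti to the α-isopropyl group on C4. One operation thus forms C1–C5 and C1–C10, both rings, the quaternary stereocentre and the ring fusion from an acyclic precursor with one stereocentre.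

Step 5
Reactants: 10 (4βH,5αH)-dauca-7,9-diene-2,6-dione
Product: 11 (4βH,5αH)-2,2-(ethylenedioxy)dauca-7,9-dien-6-one
Conditions: Me3SiOCH2CH2OSiMe3, TMSOTf (5 mol%), CH2Cl2, −78 to −20 °C
Reagents that add atoms: 1,2-bis(trimethylsilyloxy)ethane, C[Si](C)(C)OCCO[Si](C)(C)C
Why: Silyl-triflate-catalysed ketalisation: the saturated C2 ketone should react and the conjugated C6 dienone not, as is general for saturated versus conjugated ketones; the ketal shields C2 from the electrons of step 6 and the hydride of step 7.

Step 6
Reactants: 11 (4βH,5αH)-2,2-(ethylenedioxy)dauca-7,9-dien-6-one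
Product: 13 (4βH,5αH)-2,2-(ethylenedioxy)dauc-8-en-6-one, via lithium dienolate 12 (not isolated)
Conditions: Li (2.5 equiv), t-BuOH (1 equiv), NH3(l)/THF, −78 °C; isoprene; then solid NH4Cl
Reagents that add atoms: none
Why: Birch-type dissolving-metal reduction of a linear dienone: two electrons and a proton at C10 (the δ terminus) give dienolate 12, whose kinetic protonation at C7 (α) leaves the double bond at C8=C9; C5 stays α to the ketone and on the thermodynamically preferred trans side.

Step 7
Reactants: 13 (4βH,5αH)-2,2-(ethylenedioxy)dauc-8-en-6-one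
Product: 15 (4βH,5αH)-6β-hydroxydauc-8-en-2-one, via hydroxy ketal 14 (not isolated)
Conditions: NaBH4, MeOH/THF, −40 °C; then 2 M HCl, THF, rt
Reagents that add atoms: water, O
Why: Borohydride reduction under substrate control: hydride should attack C6 from the α face, anti to the axial C1 methyl that shields the β face in a 1,3-relationship (the pattern of angularly methylated trans-fused bicyclic ketones), giving the axial 6β-alcohol 14 and fixing C5; aqueous acid then hydrolyses the ketal.

Step 8
Reactants: 15 (4βH,5αH)-6β-hydroxydauc-8-en-2-one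
Product: 16 (4βH,5αH)-2,6β-bis(tert-butyldimethylsilyloxy)dauca-2,8-diene
Conditions: TBSOTf (2.5 equiv), Et3N, CH2Cl2, 0 °C to rt
Reagents that add atoms: tert-butyldimethylsilyl trifluoromethanesulfonate, CC(C)(C)[Si](C)(C)OS(=O)(=O)C(F)(F)F
Why: Silylation with soft enolisation: the reagent silylates the hindered 6β-hydroxyl and in the same operation converts the C2 ketone, which has α-hydrogens only at C3, into its silyl enol ether.

Step 9
Reactants: 16 (4βH,5αH)-2,6β-bis(tert-butyldimethylsilyloxy)dauca-2,8-diene
Product: 17 (5αH)-6β-(tert-butyldimethylsilyloxy)dauca-3,8-dien-2-one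
Conditions: Pd(OAc)2 (1.1 equiv), MeCN, 40 °C
Reagents that add atoms: none
Why: Saegusa–Ito oxidation: the palladium enolate at C3 undergoes β-hydride elimination of the C4–H, the only one available, to give the C3=C4 enone; the C4 stereocentre, having done its work in steps 4 to 7, is erased.

Step 10
Reactants: 17 (5αH)-6β-(tert-butyldimethylsilyloxy)dauca-3,8-dien-2-one
Product: 18 (5αH)-6β-(tert-butyldimethylsilyloxy)dauca-3,8-dien-2β-ol
Conditions: NaBH4, CeCl3·7H2O, MeOH, −78 to −40 °C
Reagents that add atoms: none
Why: Luche reduction: 1,2-addition of hydride to the enone from the α face, anti to the adjacent C1 methyl, should set C2 as the 2β-alcohol; silyl ether and isolated olefin are inert.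

Step 11
Reactants: 18 (5αH)-6β-(tert-butyldimethylsilyloxy)dauca-3,8-dien-2β-ol
Product: 19 (5αH)-3β,4β-epoxy-6β-(tert-butyldimethylsilyloxy)dauc-8-en-2β-ol
Conditions: VO(acac)2 (5 mol%), t-BuOOH (1.2 equiv), CH2Cl2, 0 °C to rt
Reagents that add atoms: tert-butyl hydroperoxide, CC(C)(C)OO
Why: Hydroxyl-directed epoxidation with a vanadium peroxo catalyst: the allylic 2β-hydroxyl delivers the oxygen syn, to the β face of C3=C4, which sets C4; the remote C8=C9 bond has no free hydroxyl within reach and should not be attacked.

Step 12
Reactants: 19 (5αH)-3β,4β-epoxy-6β-(tert-butyldimethylsilyloxy)dauc-8-en-2β-ol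
Product: 20 (5αH)-6β-(tert-butyldimethylsilyloxy)dauc-8-ene-2β,4β-diol
Conditions: LiAlH4, THF, 0 °C to rt
Reagents that add atoms: none
Why: Hydride opening of a trisubstituted epoxide (SN2): hydride enters at secondary C3 from the α face and the C4–O bond is kept, so C4 becomes the tertiary 4β-carbinol with the isopropyl group α; the silyl ether survives.

Step 13
Reactants: 20 (5αH)-6β-(tert-butyldimethylsilyloxy)dauc-8-ene-2β,4β-diol
Product: 21 (5αH)-2β-acetoxy-6β-(tert-butyldimethylsilyloxy)dauc-8-en-4β-ol
Conditions: Ac2O, pyridine, DMAP (cat.), CH2Cl2, rt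
Reagents that add atoms: acetic anhydride, CC(=O)OC(C)=O
Why: Selective acylation: the secondary 2β-hydroxyl is acetylated, the tertiary C4 hydroxyl should not react under DMAP catalysis at room temperature.

Step 14
Reactants: 21 (5αH)-2β-acetoxy-6β-(tert-butyldimethylsilyloxy)dauc-8-en-4β-ol
Product: 22 (5αH)-2β-acetoxydauc-8-ene-4β,6β-diol
Conditions: HF·pyridine, pyridine, THF, 0 °C to rt
Reagents that add atoms: none
Why: Fluoride-mediated desilylation under buffered conditions that leave the acetate and the tertiary alcohol untouched.

Step 15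
Reactants: 22 (5αH)-2β-acetoxydauc-8-ene-4β,6β-diol
Product: 23 (5αH)-2β-acetoxy-8β,9β-epoxydaucane-4β,6β-diol
Conditions: VO(acac)2 (10 mol%), t-BuOOH (1.5 equiv), CH2Cl2, rt
Reagents that add atoms: tert-butyl hydroperoxide, CC(C)(C)OO
Why: Hydroxyl-directed epoxidation of a homoallylic alcohol: the 6β-hydroxyl delivers the oxygen to the β face of C8=C9, against the steric bias of the C1 methyl, and sets C8 and C9.

Step 16
Reactants: 23 (5αH)-2β-acetoxy-8β,9β-epoxydaucane-4β,6β-diol; 24 3,4-dimethoxybenzoyl chloride
Product: 25 (5αH)-2β-acetoxy-8β,9β-epoxy-6β-(3,4-dimethoxybenzoyloxy)daucan-4β-ol (CNP0330776.1)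
Conditions: Et3N, DMAP, CH2Cl2, rt
Reagents that add atoms: none
Why: Nucleophile-catalysed acylation (DMAP) of the only secondary hydroxyl; the basic medium preserves the epoxide and the tertiary C4 hydroxyl should stay free.

## Compound list

1 | 2-methylpropanal | CC(C)C=O | starting material
2 | diethyl (2-oxobutyl)phosphonate | CCC(=O)CP(=O)(OCC)OCC | starting material
3 | (E)-6-methylhept-4-en-3-one | CCC(=O)/C=C/C(C)C | intermediate
4 | (2-methoxy-4-methylphenyl)boronic acid | COc1cc(C)ccc1B(O)O | starting material
5 | (R)-5-(2-methoxy-4-methylphenyl)-6-methylheptan-3-one | CCC(=O)C[C@H](C(C)C)c1ccc(C)cc1OC | intermediate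
6 | (6R)-1,1,1-trifluoro-6-(2-methoxy-4-methylphenyl)-3,7-dimethyloctane-2,4-dione (C3 unassigned) | CC(C(=O)C(F)(F)F)C(=O)C[C@H](C(C)C)c1ccc(C)cc1OC | intermediate (not isolated)
7 | (R)-2-diazo-5-(2-methoxy-4-methylphenyl)-6-methylheptan-3-one | CC(=[N+]=[N-])C(=O)C[C@H](C(C)C)c1ccc(C)cc1OC | intermediate
8 | norcaradiene: (4βH)-6-methoxy-5,10-cyclodauca-6,8-dien-2-one (cyclopropane C1–C5–C10) | COC1=CC(C)=C[C@H]2[C@]3(C)C(=O)C[C@H](C(C)C)[C@]123 | intermediate (not isolated)
9 | (4βH)-6-methoxydauca-5,7,9-trien-2-one | COC1=C2[C@@H](C(C)C)CC(=O)[C@@]2(C)C=CC(C)=C1 | intermediate (not isolated)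
10 | (4βH,5αH)-dauca-7,9-diene-2,6-dione | O=C2C=C(C)C=C[C@]3(C)C(=O)C[C@H](C(C)C)[C@@H]23 | intermediate
11 | (4βH,5αH)-2,2-(ethylenedioxy)dauca-7,9-dien-6-one | O=C2C=C(C)C=C[C@]3(C)C4(OCCO4)C[C@H](C(C)C)[C@@H]23 | intermediate
12 | lithium (4βH,5αH)-2,2-(ethylenedioxy)dauca-6,8-dien-6-olate | [Li+].[O-]C2=CC(C)=CC[C@]3(C)C4(OCCO4)C[C@H](C(C)C)[C@@H]23 | intermediate (not isolated)
13 | (4βH,5αH)-2,2-(ethylenedioxy)dauc-8-en-6-one | O=C2CC(C)=CC[C@]3(C)C4(OCCO4)C[C@H](C(C)C)[C@@H]23 | intermediate
14 | (4βH,5αH)-2,2-(ethylenedioxy)dauc-8-en-6β-ol | O[C@H]2CC(C)=CC[C@]3(C)C4(OCCO4)C[C@H](C(C)C)[C@@H]23 | intermediate (not isolated)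
15 | (4βH,5αH)-6β-hydroxydauc-8-en-2-one | O[C@H]2CC(C)=CC[C@]3(C)C(=O)C[C@H](C(C)C)[C@@H]23 | intermediate
16 | (4βH,5αH)-2,6β-bis(tert-butyldimethylsilyloxy)dauca-2,8-diene | CC(C)(C)[Si](C)(C)O[C@H]2CC(C)=CC[C@]3(C)C(O[Si](C)(C)C(C)(C)C)=C[C@H](C(C)C)[C@@H]23 | intermediate
17 | (5αH)-6β-(tert-butyldimethylsilyloxy)dauca-3,8-dien-2-one | CC(C)(C)[Si](C)(C)O[C@H]2CC(C)=CC[C@]3(C)C(=O)C=C(C(C)C)[C@@H]23 | intermediate
18 | (5αH)-6β-(tert-butyldimethylsilyloxy)dauca-3,8-dien-2β-ol | CC(C)(C)[Si](C)(C)O[C@H]2CC(C)=CC[C@]3(C)[C@@H](O)C=C(C(C)C)[C@@H]23 | intermediate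
19 | (5αH)-3β,4β-epoxy-6β-(tert-butyldimethylsilyloxy)dauc-8-en-2β-ol | CC(C)(C)[Si](C)(C)O[C@H]2CC(C)=CC[C@]3(C)[C@@H](O)[C@H]4O[C@@]4(C(C)C)[C@@H]23 | intermediate
20 | (5αH)-6β-(tert-butyldimethylsilyloxy)dauc-8-ene-2β,4β-diol | CC(C)(C)[Si](C)(C)O[C@H]2CC(C)=CC[C@]3(C)[C@@H](O)C[C@](O)(C(C)C)[C@@H]23 | intermediate
21 | (5αH)-2β-acetoxy-6β-(tert-butyldimethylsilyloxy)dauc-8-en-4β-ol | CC(C)(C)[Si](C)(C)O[C@H]2CC(C)=CC[C@]3(C)[C@@H](OC(C)=O)C[C@](O)(C(C)C)[C@@H]23 | intermediate
22 | (5αH)-2β-acetoxydauc-8-ene-4β,6β-diol | O[C@H]2CC(C)=CC[C@]3(C)[C@@H](OC(C)=O)C[C@](O)(C(C)C)[C@@H]23 | intermediate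
23 | (5αH)-2β-acetoxy-8β,9β-epoxydaucane-4β,6β-diol | O[C@H]2C[C@@]3(C)O[C@H]3C[C@]3(C)[C@@H](OC(C)=O)C[C@](O)(C(C)C)[C@@H]23 | intermediate
24 | 3,4-dimethoxybenzoyl chloride | COc1ccc(C(Cl)=O)cc1OC | starting material
25 | (5αH)-2β-acetoxy-8β,9β-epoxy-6β-(3,4-dimethoxybenzoyloxy)daucan-4β-ol (CNP0330776.1) | COc1ccc(C(=O)O[C@H]2C[C@@]3(C)O[C@H]3C[C@]3(C)[C@@H](OC(C)=O)C[C@](O)(C(C)C)[C@@H]23)cc1OC | target

## Step count and least certain steps

Total step count: 16. Longest linear sequence: 16 steps (1 to 25); 2, 4 and 24 enter as bought partners.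

Step 4 (key step). Most likely to go wrong: diversion of the carbenoid into insertion at the tertiary C–H of the isopropyl group (also a five-membered transition state) or into 1,2-hydride shift from the methyl group, and incomplete relay of configuration from C4 to C1 and C5. The fallback removes the isopropyl group from the cyclisation substrate and sets C1 by a chiral catalyst instead of by C4. It sets out from 4 and comes back at 10. Rhodium-catalysed conjugate addition of 4 to pent-1-en-3-one gives 1-(2-methoxy-4-methylphenyl)pentan-3-one F1. Diazo transfer as in step 3, through the trifluoroacetyl diketone F2, gives 2-diazo-5-(2-methoxy-4-methylphenyl)pentan-3-one F3; the regioisomer from enolisation towards the aryl side would have to be separated. Enantioselective Buchner cyclisation with [Cu(MeCN)4]PF6 and 2,2'-isopropylidenebis(4-tert-butyl-2-oxazoline) (one enantiomer, whichever leads to the 1S series) gives, through the norcaradiene F4, the trienol methyl ether F5. DDQ in wet CH2Cl2 dehydrogenates the enol ether to the cross-conjugated trienone F6. Conjugate addition of (i-Pr)2CuLi at C4, anti to the C1 methyl, gives the lithium enolate F7, and equilibrating protonation at C5 returns to 10.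

Step 6. Most likely to go wrong: protonation of the dienolate at C9 instead of C7 on quenching, or isomerisation of the β,γ-enone into conjugation, because the conjugated enone is the more stable isomer; over-reduction of the C6 carbonyl is a lesser risk. The fallback sets the olefin position by deconjugation rather than by reduction. It sets out from 11 and comes back at 13. Hydrogenation of only the disubstituted C9=C10 bond (H2, RhCl(PPh3)3, benzene) gives the conjugated enone F8. KOt-Bu in t-BuOH removes a γ-proton at C9 to form the extended potassium dienolate F9, and rapid quenching with aqueous AcOH protonates it kinetically at C7 to give 13.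

Step 7. Most likely to go wrong: poor facial selectivity at C6, because the α-isopropyl group on C4 hinders the α face that the hydride has to use, in competition with the C1 methyl on the β face. The fallback replaces facial selection by invertive substitution. It sets out from 13 and comes back at 15. Reduction of 13 under thermodynamic control (Na, i-PrOH, toluene) should give the equatorial alcohol, the 6α-hydroxy ketal F10, and 2 M HCl in THF the 6α-hydroxy ketone F11. Mitsunobu reaction with 4-nitrobenzoic acid (PPh3, DIAD, toluene) gives the 6β-(4-nitrobenzoate) F12 with inversion, and K2CO3 in MeOH gives 15.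

Step 15. Most likely to go wrong: loss of facial control, because the directing hydroxyl is axial and crowded and the undirected reaction prefers the α face. The fallback builds the β-epoxide by anti addition and ring closure instead of by oxygen delivery. It sets out from 22 and comes back at 25, bypassing 23. Acylation of 22 with 24 (Et3N, DMAP) gives the olefinic diester F13. NBS in aqueous DME, with water in large excess to outrun the C4 hydroxyl, should form the bromonium ion on the open α face and be opened by water at tertiary C8 from the β face, giving the bromohydrin F14 (8β-OH, 9α-Br). DBU then closes the epoxide with inversion at C9 to give 25.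

## Further compounds

F1 | step 4 | 1-(2-methoxy-4-methylphenyl)pentan-3-one | CCC(=O)CCc1ccc(C)cc1OC
F2 | step 4 | 1,1,1-trifluoro-6-(2-methoxy-4-methylphenyl)-3-methylhexane-2,4-dione | CC(C(=O)C(F)(F)F)C(=O)CCc1ccc(C)cc1OC
F3 | step 4 | 2-diazo-5-(2-methoxy-4-methylphenyl)pentan-3-one | CC(=[N+]=[N-])C(=O)CCc1ccc(C)cc1OC
F4 | step 4 | norcaradiene: 11,12,13-trinor-6-methoxy-5,10-cyclodauca-6,8-dien-2-one | COC1=CC(C)=C[C@H]2[C@]3(C)C(=O)CC[C@]123
F5 | step 4 | 11,12,13-trinor-6-methoxydauca-5,7,9-trien-2-one (des-isopropyl 9) | COC1=C2CCC(=O)[C@@]2(C)C=CC(C)=C1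
F6 | step 4 | 11,12,13-trinordauca-4,7,9-triene-2,6-dione | O=C2C=C(C)C=C[C@]3(C)C(=O)CC=C23
F7 | step 4 | lithium (4βH)-2-oxodauca-5,7,9-trien-6-olate | [Li+].[O-]C1=C2[C@@H](C(C)C)CC(=O)[C@@]2(C)C=CC(C)=C1
F8 | step 6 | (4βH,5αH)-2,2-(ethylenedioxy)dauc-7-en-6-one | O=C2C=C(C)CC[C@]3(C)C4(OCCO4)C[C@H](C(C)C)[C@@H]23
F9 | step 6 | potassium (4βH,5αH)-2,2-(ethylenedioxy)dauca-6,8-dien-6-olate | [K+].[O-]C2=CC(C)=CC[C@]3(C)C4(OCCO4)C[C@H](C(C)C)[C@@H]23
F10 | step 7 | (4βH,5αH)-2,2-(ethylenedioxy)dauc-8-en-6α-ol | O[C@@H]2CC(C)=CC[C@]3(C)C4(OCCO4)C[C@H](C(C)C)[C@@H]23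
F11 | step 7 | (4βH,5αH)-6α-hydroxydauc-8-en-2-one | O[C@@H]2CC(C)=CC[C@]3(C)C(=O)C[C@H](C(C)C)[C@@H]23
F12 | step 7 | (4βH,5αH)-6β-(4-nitrobenzoyloxy)dauc-8-en-2-one | O=C(O[C@H]2CC(C)=CC[C@]3(C)C(=O)C[C@H](C(C)C)[C@@H]23)c1ccc(cc1)[N+](=O)[O-]
F13 | step 15 | (5αH)-2β-acetoxy-6β-(3,4-dimethoxybenzoyloxy)dauc-8-en-4β-ol | COc1ccc(C(=O)O[C@H]2CC(C)=CC[C@]3(C)[C@@H](OC(C)=O)C[C@](O)(C(C)C)[C@@H]23)cc1OC
F14 | step 15 | (5αH)-2β-acetoxy-9α-bromo-6β-(3,4-dimethoxybenzoyloxy)daucane-4β,8β-diol | COc1ccc(C(=O)O[C@H]2C[C@@](C)(O)[C@H](Br)C[C@]3(C)[C@@H](OC(C)=O)C[C@](O)(C(C)C)[C@@H]23)cc1OC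
A1 | alternative 1 | 8,9-seco diene corresponding to 20 (C1 allyl; C5 carrying CH(OTBS)CH2C(CH3)=CH2; 2β,4β-diol) | CC(C)(C)[Si](C)(C)O[C@@H](CC(C)=C)[C@@H]1[C@@](O)(C(C)C)C[C@H](O)[C@@]1(C)CC=C
A2 | alternative 2 | cis-decalin hydroxy mesylate (daucane atom labels, ring fusion C1–C6): 6β-hydroxy-5β-mesyloxy-4-isopropyl-1β,8-dimethylbicyclo[4.4.0]deca-3,8-dien-2-one | CC1=CC[C@]2(C)C(=O)C=C(C(C)C)[C@@H](OS(C)(=O)=O)[C@]2(O)C1
A3 | alternative 2 | (5αH)-dauca-3,8-diene-2,6-dione | O=C2CC(C)=CC[C@]3(C)C(=O)C=C(C(C)C)[C@@H]23
A4 | alternative 3 | 4-methylcyclopentane-1,3-dione carrying on C2 (daucane C5) the acetonide-protected chain C4(O)(i-Pr)–C3H2–C2H(O)–C1(CH3)=C10H2 | CC1CC(=O)C(C1=O)[C@@]2(C(C)C)C[C@@H](C(C)=C)OC(C)(C)O2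
A5 | alternative 3 | (5αH)-2β,4β-(isopropylidenedioxy)daucane-6,9-dione | O=C2CC(C)C(=O)C[C@]3(C)[C@@H]4C[C@](OC(C)(C)O4)(C(C)C)[C@@H]23
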